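The quaternary centre C4 is traced back to a Cs-symmetric 4-alkyl-4-methoxycyclohexa-2,5-dienone in which C4 is not yet stereogenic. Because C7 lies two bonds from C4, a temporary hydroxyl on C7 reaches C5 of either enone arm through a tetrahydrofuran fused across C4–C5. One base-mediated oxa-Michael closure forms the C5–O bond, the cis-fused ring and both ring stereocentres, the C8 methyl group choosing the arm. The precursor, dienone 7, comes from dearomatising a 1,2-diarylpropanol made by dynamic kinetic resolution. The benzylic C7–O bond is later cut reductively, so the tether oxygen ends as the C5 methoxy oxygen.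

Key step: step 6

Numbering: ring C1 (C=O), C2 (allyl-bearing), C3, C4 (quaternary), C5 (methoxy-bearing), C6; side chain C8 (methine on C4) and C7 (benzylic).

Remark: the (R)-XylBINAP/(R)-DAIPEN ruthenium catalyst is assumed to give the 1S carbinol, the sense it shows with simple aryl alkyl ketones; otherwise its antipode would be used.

Step 1
Reactants: 1 propiovanillone
Product: 2 1-[3-methoxy-4-(triisopropylsilyloxy)phenyl]propan-1-one
Conditions: TIPSCl, imidazole, DMF, 23 °C
Reagents that add atoms: chlorotriisopropylsilane, CC(C)[Si](Cl)(C(C)C)C(C)C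
Why: Imidazole-promoted silyl ether formation on the phenol is routine, and the bulky triisopropylsilyl group is chosen because it should survive tert-butoxide, hydrogenation, iodine(III), trifluoroacetic acid and palladium and is cleaved by fluoride at the end.

Step 2
Reactants: 2 silyl-protected propiovanillone; 3 1-(benzyloxy)-4-bromobenzene
Product: 4 rac-2-[4-(benzyloxy)phenyl]-1-[3-methoxy-4-(triisopropylsilyloxy)phenyl]propan-1-one
Conditions: Pd2(dba)3 (1.5 mol%), Xantphos (3.6 mol%), NaOtBu (1.3 equiv), toluene, 70 °C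
Reagents that add atoms: none
Why: Palladium-catalysed α-arylation of the ketone enolate (Buchwald–Hartwig type) is well established for propiophenones and aryl bromides and stops after one arylation because the product enolate is too hindered to couple again, while the new C8 centre is formed racemic and is left base-labile on purpose.

Step 3
Reactants: 4 racemic α-aryl ketone
Product: 5 (1S,2S)-2-[4-(benzyloxy)phenyl]-1-[3-methoxy-4-(triisopropylsilyloxy)phenyl]propan-1-ol
Conditions: trans-RuCl2[(R)-xylbinap][(R)-daipen] (0.5 mol%), t-BuOK (0.2 equiv), H2 (10 atm), i-PrOH, 25 °C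
Reagents that add atoms: none
Why: Noyori asymmetric hydrogenation with dynamic kinetic resolution: tert-butoxide racemises the acidic C8–H of 4 faster than the ketone is reduced, the chiral Ru diphosphine/diamine catalyst fixes C7 as S by face-selective outer-sphere hydride transfer, and the Felkin–Anh preference (α-aryl group anti to the incoming hydride, which Ru–diamine catalysts follow strongly) lets only the C8 enantiomer react that gives the (1S,2S) alcohol.

Step 4
Reactants: 5 (1S,2S) benzyl ether alcohol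
Product: 6 4-{(1S,2S)-1-hydroxy-1-[3-methoxy-4-(triisopropylsilyloxy)phenyl]propan-2-yl}phenol
Conditions: H2 (1 atm), 10% Pd/C, EtOAc, 23 °C
Reagents that add atoms: none
Why: Heterogeneous hydrogenolysis cleaves the phenolic benzyl ether much faster than the secondary benzylic C–OH bond under neutral conditions, and neither the silyl ether nor the two stereocentres are affected.

Step 5
Reactants: 6 (1S,2S) phenol
Product: 7 4-{(1S,2R)-1-hydroxy-1-[3-methoxy-4-(triisopropylsilyloxy)phenyl]propan-2-yl}-4-methoxycyclohexa-2,5-dien-1-one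
Conditions: PhI(OAc)2 (1.1 equiv), MeOH, 0 °C
Reagents that add atoms: methanol, CO
Why: Hypervalent-iodine oxidative dearomatisation of a para-alkylphenol in methanol captures the phenoxenium intermediate at the para carbon as the 4-methoxy dienone, whose two enone arms are equivalent so that C4 poses no stereochemical question, while the silyl ether protects the second arene from oxidation and C8 changes its descriptor from S to R only because the CIP priorities change.

Step 6
Reactants: 7 symmetric dienone with the C7 hydroxyl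
Product: 8 (2S,3R,3aR,7aS)-3a-methoxy-2-[3-methoxy-4-(triisopropylsilyloxy)phenyl]-3-methyl-2,3,3a,7a-tetrahydro-1-benzofuran-6(7H)-one
Conditions: DBU (0.2 equiv), CH2Cl2, 23 °C, until the adduct ratio is constant
Reagents that add atoms: none
Why: DBU reversibly turns the C7 hydroxyl into an alkoxide that adds to C5 of one enone arm, and the resulting enolate is protonated at C6; this is the known base-mediated intramolecular oxa-Michael desymmetrisation of 4-substituted cyclohexa-2,5-dienones that carry a tethered alcohol. The tetrahydrofuran ring closes in the 5-exo-trig mode through the new C5–O bond. C5 is controlled by the tether, since the O–C7–C8 link can only reach the dienone face on which C8 stands, which enforces the cis ring fusion. C4 is controlled by the C8 and C7 centres set in step 3: retro-Michael opening lets the two arm adducts equilibrate, and 8, in which the C8 methyl is on the convex face, syn to the C4 methoxy group and trans to the aryl group, should be favoured because the other adduct forces that methyl onto the concave face against the vinylic CH and the ring methylene. The step thus needs only selection between the two diastereotopic arms, and the reversibility together with the (1S,2R) side chain is what secures it; the aryl group on the concave face of 8 is the accepted cost.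

Step 7
Reactants: 8 cis-fused enone
Product: 9 (2S,3R,3aS,7aS)-5-iodo-3a-methoxy-2-[3-methoxy-4-(triisopropylsilyloxy)phenyl]-3-methyl-2,3,3a,7a-tetrahydro-1-benzofuran-6(7H)-one
Conditions: I2 (2 equiv), pyridine/CH2Cl2 (1:1), 0 to 23 °C
Reagents that add atoms: iodine, II
Why: Johnson α-iodination of the enone (conjugate addition of pyridine at C3, iodination of the enolate at C2, loss of pyridine) is regiospecific for C2, and pyridine is too weak a base to reopen the β-alkoxy ketone or to touch the silyl ether.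

Step 8
Reactants: 9 α-iodoenone
Product: 10 (2S,3R,3aR,7aS)-5-allyl-3a-methoxy-2-[3-methoxy-4-(triisopropylsilyloxy)phenyl]-3-methyl-2,3,3a,7a-tetrahydro-1-benzofuran-6(7H)-one
Conditions: allylSnBu3, Pd2(dba)3 (5 mol%), AsPh3 (20 mol%), CuI (10 mol%), DMF, 50 °C
Reagents that add atoms: allyltributylstannane, C=CC[Sn](CCCC)(CCCC)CCCC
Why: Stille cross-coupling of the α-iodoenone with the allylstannane, accelerated by triphenylarsine and copper(I), forms the C2–allyl bond under neutral conditions that leave the β-alkoxy ketone, the silyl ether and all stereocentres untouched.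

Step 9
Reactants: 10 allylated bicyclic ether
Product: 11 (4S,5S)-2-allyl-5-hydroxy-4-methoxy-4-{(2R)-1-[3-methoxy-4-(triisopropylsilyloxy)phenyl]propan-2-yl}cyclohex-2-en-1-one
Conditions: Et3SiH (5 equiv), TFA (10 equiv), CH2Cl2, −20 to 0 °C
Reagents that add atoms: none
Why: Acid-mediated ionisation of the 4-silyloxy-3-methoxybenzylic ether (the reactivity used to cleave p-methoxybenzyl ethers) gives the C7 cation, which triethylsilane should reduce (ionic hydrogenation) faster than it can lose the C8 proton, so C7 becomes CH2, the tether oxygen stays on C5 as a hydroxyl of unchanged configuration, and the cut is made while the carbocycle carries no enol ether that could trap the cation at C6.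

Step 10
Reactants: 11 β-hydroxy ketone
Product: 12 (4S,5S)-2-allyl-4,5-dimethoxy-4-{(2R)-1-[3-methoxy-4-(triisopropylsilyloxy)phenyl]propan-2-yl}cyclohex-2-en-1-one
Conditions: Me3OBF4, 1,8-bis(dimethylamino)naphthalene, 4 Å MS, CH2Cl2, 23 °C
Reagents that add atoms: trimethyloxonium tetrafluoroborate, C[O+](C)C.F[B-](F)(F)F
Why: O-Methylation of the hindered secondary alcohol with Meerwein's salt and a non-nucleophilic proton scavenger fixes the methyl group on the C5 oxygen while C5 is still sp3, which avoids base-induced β-elimination of the β-hydroxy ketone and the regiochemical ambiguity of methylating a 1,3-dicarbonyl enol.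

Step 11
Reactants: 12 β-methoxy ketone
Product: 14 (4S)-2-allyl-4,5-dimethoxy-4-{(2R)-1-[3-methoxy-4-(triisopropylsilyloxy)phenyl]propan-2-yl}cyclohexa-2,5-dien-1-one, via trimethylsilyl dienol ether 13 (not isolated)
Conditions: TMSOTf, Et3N, CH2Cl2, 0 °C; then Pd(OAc)2 (1.1 equiv), MeCN, 23 °C
Reagents that add atoms: trimethylsilyl trifluoromethanesulfonate, C[Si](C)(C)OS(=O)(=O)C(F)(F)F (its silyl group is held in 13 only)
Why: Saegusa–Ito oxidation: soft enolisation can occur only towards C6 (C2 bears no hydrogen) and gives the 2-silyloxydiene 13 without a free enolate that could expel the C5 methoxide, and Pd(OAc)2 then forms the C6 palladium enolate and eliminates the C5 hydrogen as hydride to give the C5=C6 enol ether, which removes the C5 stereocentre and leaves C4 and C8 untouched.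

Step 12
Reactants: 14 silyl-protected dienone
Product: 15 (4S)-2-allyl-4-[(2R)-1-(4-hydroxy-3-methoxyphenyl)propan-2-yl]-4,5-dimethoxycyclohexa-2,5-dien-1-one
Conditions: TBAF (1.1 equiv), AcOH (1.1 equiv), THF, 0 °C
Reagents that add atoms: none
Why: Fluoride-mediated desilylation of the aryl silyl ether, buffered with acetic acid so that the phenoxide is protonated at once, should free the phenol without touching the dienone, the enol ether or the allyl group, and with C7 now a methylene no quinone-methide pathway is open.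

Compound list
1 | propiovanillone, 1-(4-hydroxy-3-methoxyphenyl)propan-1-one | CCC(=O)c1ccc(O)c(OC)c1 | starting material
2 | 1-[3-methoxy-4-(triisopropylsilyloxy)phenyl]propan-1-one | CCC(=O)c1ccc(O[Si](C(C)C)(C(C)C)C(C)C)c(OC)c1 | intermediate
3 | 1-(benzyloxy)-4-bromobenzene | Brc1ccc(OCc2ccccc2)cc1 | starting material
4 | rac-2-[4-(benzyloxy)phenyl]-1-[3-methoxy-4-(triisopropylsilyloxy)phenyl]propan-1-one | CC(C(=O)c1ccc(O[Si](C(C)C)(C(C)C)C(C)C)c(OC)c1)c1ccc(OCc2ccccc2)cc1 | intermediate
5 | (1S,2S)-2-[4-(benzyloxy)phenyl]-1-[3-methoxy-4-(triisopropylsilyloxy)phenyl]propan-1-ol | O(Cc1ccccc1)c1ccc(cc1)[C@H](C)[C@H](O)c1ccc(O[Si](C(C)C)(C(C)C)C(C)C)c(OC)c1 | intermediate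
6 | 4-{(1S,2S)-1-hydroxy-1-[3-methoxy-4-(triisopropylsilyloxy)phenyl]propan-2-yl}phenol | Oc1ccc(cc1)[C@H](C)[C@H](O)c1ccc(O[Si](C(C)C)(C(C)C)C(C)C)c(OC)c1 | intermediate
7 | 4-{(1S,2R)-1-hydroxy-1-[3-methoxy-4-(triisopropylsilyloxy)phenyl]propan-2-yl}-4-methoxycyclohexa-2,5-dien-1-one | COC1([C@H](C)[C@H](O)c2ccc(O[Si](C(C)C)(C(C)C)C(C)C)c(OC)c2)C=CC(=O)C=C1 | intermediate
8 | (2S,3R,3aR,7aS)-3a-methoxy-2-[3-methoxy-4-(triisopropylsilyloxy)phenyl]-3-methyl-2,3,3a,7a-tetrahydro-1-benzofuran-6(7H)-one (cis-fused; methyl syn to 3a-methoxy, anti to aryl) | O=C1C=C[C@@]2(OC)[C@H](C)[C@@H](c3ccc(O[Si](C(C)C)(C(C)C)C(C)C)c(OC)c3)O[C@H]2C1 | intermediate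
9 | (2S,3R,3aS,7aS)-5-iodo-3a-methoxy-2-[3-methoxy-4-(triisopropylsilyloxy)phenyl]-3-methyl-2,3,3a,7a-tetrahydro-1-benzofuran-6(7H)-one | O=C1C(I)=C[C@@]2(OC)[C@H](C)[C@@H](c3ccc(O[Si](C(C)C)(C(C)C)C(C)C)c(OC)c3)O[C@H]2C1 | intermediate
10 | (2S,3R,3aR,7aS)-5-allyl-3a-methoxy-2-[3-methoxy-4-(triisopropylsilyloxy)phenyl]-3-methyl-2,3,3a,7a-tetrahydro-1-benzofuran-6(7H)-one | O=C1C(CC=C)=C[C@@]2(OC)[C@H](C)[C@@H](c3ccc(O[Si](C(C)C)(C(C)C)C(C)C)c(OC)c3)O[C@H]2C1 | intermediate
11 | (4S,5S)-2-allyl-5-hydroxy-4-methoxy-4-{(2R)-1-[3-methoxy-4-(triisopropylsilyloxy)phenyl]propan-2-yl}cyclohex-2-en-1-one (4-methoxy and 5-hydroxy trans) | O=C1C(CC=C)=C[C@@](OC)([C@H](C)Cc2ccc(O[Si](C(C)C)(C(C)C)C(C)C)c(OC)c2)[C@@H](O)C1 | intermediate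
12 | (4S,5S)-2-allyl-4,5-dimethoxy-4-{(2R)-1-[3-methoxy-4-(triisopropylsilyloxy)phenyl]propan-2-yl}cyclohex-2-en-1-one | O=C1C(CC=C)=C[C@@](OC)([C@H](C)Cc2ccc(O[Si](C(C)C)(C(C)C)C(C)C)c(OC)c2)[C@@H](OC)C1 | intermediate
13 | (5S,6S)-3-allyl-5,6-dimethoxy-5-{(2R)-1-[3-methoxy-4-(triisopropylsilyloxy)phenyl]propan-2-yl}-2-(trimethylsilyloxy)cyclohexa-1,3-diene | C=CCC1=C[C@@](OC)([C@H](C)Cc2ccc(O[Si](C(C)C)(C(C)C)C(C)C)c(OC)c2)[C@@H](OC)C=C1O[Si](C)(C)C | intermediate (not isolated)
14 | (4S)-2-allyl-4,5-dimethoxy-4-{(2R)-1-[3-methoxy-4-(triisopropylsilyloxy)phenyl]propan-2-yl}cyclohexa-2,5-dien-1-one | C=CCC1=C[C@@](OC)([C@H](C)Cc2ccc(O[Si](C(C)C)(C(C)C)C(C)C)c(OC)c2)C(OC)=CC1=O | intermediate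
15 | (4S)-2-allyl-4-[(2R)-1-(4-hydroxy-3-methoxyphenyl)propan-2-yl]-4,5-dimethoxycyclohexa-2,5-dien-1-one (CNP0370214.1) | C=CCC1=C[C@@](OC)([C@H](C)Cc2ccc(O)c(OC)c2)C(OC)=CC1=O | target

Total step count: 12. Longest linear sequence: 12 steps (1 to 15).

Steps most likely to fail

Step 6. Arm selection under equilibration may be incomplete or reversed, because only the C8 methyl group favours the required arm while the aryl group must go to the concave face. The fallback changes the tether to the C7 epimer, for which methyl and aryl are both convex in the adduct of the same C4 configuration. Setting out from 5, Mitsunobu inversion at C7 (4-nitrobenzoic acid, PPh3, DIAD, THF) should give the (1R,2S) 4-nitrobenzoate F1, and brief methanolysis (K2CO3, MeOH, 0 °C) the erythro alcohol F2. Under the conditions of steps 4 to 8, F2 should give in turn the erythro phenol F3, the C7-epimeric dienone F4, the all-convex oxa-Michael adduct F5, the iodoenone F6 and the allyl enone F7. Ionic hydrogenation of F7 as in step 9 erases C7, and the fallback comes back to the route at 11.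

Step 9. The benzylic cation may lose the C8 proton and be re-protonated, which would erode C8, or the β-hydroxy ketone may dehydrate in acid. The fallback cuts the C7–O bond anionically after the enol ether is in place. Setting out from 10, Saegusa oxidation under the conditions of step 11, through the silyl dienol ether F8, should give the bicyclic vinylogous ester F9. TBAF then frees the phenol F10, whose phenoxide expels the vinylogous carboxylate to give the quinone methide F11, and NaBH4 present in the same flask reduces it to the hydroxydienone F12. Methylation of this vinylogous acid with TMSCHN2 in MeOH/toluene, with separation from the regioisomeric enol ether, comes back to the route at 15.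

Step 11. Methoxide may be lost from C5 by β-elimination during enolisation or from the palladium enolate, and the allyl double bond may migrate under palladium hydride. The fallback reaches the enol ether through the oxidation level of C5 and not by dehydrogenation. Setting out from 11, Dess–Martin oxidation should give the ene-1,3-dione F13, and O-methylation of its enol (TMSCHN2, MeOH), with separation from the regioisomeric enol ether, comes back to the route at 14.

Further compounds
F1 | step 6 | (1R,2S)-2-[4-(benzyloxy)phenyl]-1-[3-methoxy-4-(triisopropylsilyloxy)phenyl]propyl 4-nitrobenzoate | O(Cc1ccccc1)c1ccc(cc1)[C@H](C)[C@@H](OC(=O)c1ccc(cc1)[N+](=O)[O-])c1ccc(O[Si](C(C)C)(C(C)C)C(C)C)c(OC)c1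
F2 | step 6 | (1R,2S)-2-[4-(benzyloxy)phenyl]-1-[3-methoxy-4-(triisopropylsilyloxy)phenyl]propan-1-ol | O(Cc1ccccc1)c1ccc(cc1)[C@H](C)[C@@H](O)c1ccc(O[Si](C(C)C)(C(C)C)C(C)C)c(OC)c1
F3 | step 6 | 4-{(1R,2S)-1-hydroxy-1-[3-methoxy-4-(triisopropylsilyloxy)phenyl]propan-2-yl}phenol | Oc1ccc(cc1)[C@H](C)[C@@H](O)c1ccc(O[Si](C(C)C)(C(C)C)C(C)C)c(OC)c1
F4 | step 6 | 4-{(1R,2R)-1-hydroxy-1-[3-methoxy-4-(triisopropylsilyloxy)phenyl]propan-2-yl}-4-methoxycyclohexa-2,5-dien-1-one | COC1([C@H](C)[C@@H](O)c2ccc(O[Si](C(C)C)(C(C)C)C(C)C)c(OC)c2)C=CC(=O)C=C1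
F5 | step 6 | (2R,3R,3aR,7aS)-3a-methoxy-2-[3-methoxy-4-(triisopropylsilyloxy)phenyl]-3-methyl-2,3,3a,7a-tetrahydro-1-benzofuran-6(7H)-one | O=C1C=C[C@@]2(OC)[C@H](C)[C@H](c3ccc(O[Si](C(C)C)(C(C)C)C(C)C)c(OC)c3)O[C@H]2C1
F6 | step 6 | (2R,3R,3aS,7aS)-5-iodo-3a-methoxy-2-[3-methoxy-4-(triisopropylsilyloxy)phenyl]-3-methyl-2,3,3a,7a-tetrahydro-1-benzofuran-6(7H)-one | O=C1C(I)=C[C@@]2(OC)[C@H](C)[C@H](c3ccc(O[Si](C(C)C)(C(C)C)C(C)C)c(OC)c3)O[C@H]2C1
F7 | step 6 | (2R,3R,3aR,7aS)-5-allyl-3a-methoxy-2-[3-methoxy-4-(triisopropylsilyloxy)phenyl]-3-methyl-2,3,3a,7a-tetrahydro-1-benzofuran-6(7H)-one | O=C1C(CC=C)=C[C@@]2(OC)[C@H](C)[C@H](c3ccc(O[Si](C(C)C)(C(C)C)C(C)C)c(OC)c3)O[C@H]2C1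
F8 | step 9 | (2S,3R,3aR,7aS)-5-allyl-3a-methoxy-2-[3-methoxy-4-(triisopropylsilyloxy)phenyl]-3-methyl-6-(trimethylsilyloxy)-2,3,3a,7a-tetrahydro-1-benzofuran | C=CCC1=C[C@@]2(OC)[C@H](C)[C@@H](c3ccc(O[Si](C(C)C)(C(C)C)C(C)C)c(OC)c3)O[C@H]2C=C1O[Si](C)(C)C
F9 | step 9 | (2S,3R,3aR)-5-allyl-3a-methoxy-2-[3-methoxy-4-(triisopropylsilyloxy)phenyl]-3-methyl-3,3a-dihydro-1-benzofuran-6(2H)-one | C=CCC1=C[C@@]2(OC)[C@H](C)[C@@H](c3ccc(O[Si](C(C)C)(C(C)C)C(C)C)c(OC)c3)OC2=CC1=O
F10 | step 9 | (2S,3R,3aR)-5-allyl-2-(4-hydroxy-3-methoxyphenyl)-3a-methoxy-3-methyl-3,3a-dihydro-1-benzofuran-6(2H)-one | C=CCC1=C[C@@]2(OC)[C@H](C)[C@@H](c3ccc(O)c(OC)c3)OC2=CC1=O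
F11 | step 9 | (4S)-2-allyl-5-hydroxy-4-methoxy-4-[(2R)-1-(3-methoxy-4-oxocyclohexa-2,5-dien-1-ylidene)propan-2-yl]cyclohexa-2,5-dien-1-one | C=CCC1=C[C@@](OC)([C@H](C)C=C2C=CC(=O)C(OC)=C2)C(O)=CC1=O
F12 | step 9 | (4S)-2-allyl-5-hydroxy-4-[(2R)-1-(4-hydroxy-3-methoxyphenyl)propan-2-yl]-4-methoxycyclohexa-2,5-dien-1-one | C=CCC1=C[C@@](OC)([C@H](C)Cc2ccc(O)c(OC)c2)C(O)=CC1=O
F13 | step 11 | (6S)-4-allyl-6-methoxy-6-{(2R)-1-[3-methoxy-4-(triisopropylsilyloxy)phenyl]propan-2-yl}cyclohex-4-ene-1,3-dione | O=C1C(CC=C)=C[C@@](OC)([C@H](C)Cc2ccc(O[Si](C(C)C)(C(C)C)C(C)C)c(OC)c2)C(=O)C1
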